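## Structural features

The target is a linear procyanidin tetramer of four (−)-epicatechin units, each a (2R,3R)-2-arylchroman-3-ol with a phloroglucinol-type ring A, a pyran ring and a catechol ring B, the C2 aryl and the C3 hydroxyl being cis. Three carbon–carbon interflavan bonds join the units: C4 of unit 1 to C6 of unit 2, C4 of unit 2 to C8 of unit 3, and C4 of unit 3 to C6 of unit 4. In units 1 to 3 the C4 substituent is trans to the C3 hydroxyl (4β), so each of these units has three contiguous stereocentres (C2, C3, C4) and unit 4 has two, eleven in all. The fragile groups are the twenty phenols (air- and base-sensitive catechols), the acid-labile interflavan bonds and the base-epimerisable C2 centres, so the final unmasking has to be neutral and reductive. The real difficulty is the two 4→6 bonds, because a flavan C4 cation normally attacks C8 of an unblocked partner, together with joining four units without statistical oligomerisation. The upper half (units 1 and 2) and the lower half (units 3 and 4) are the same 4β→6 dimer, so one dimer can serve as both halves. The key step exploits unit 1: C3 (oxygen-bearing) and C4 (bearing C6 of unit 2) are adjacent trans stereocentres next to the phenolic oxygen of ring A, which is the pattern of a glycolaldehyde unit (C2–C3) added to the o-quinone methide C4=C4a–C8a=O of ring A.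

## Logic of the disconnections

22 from 21: twenty O–benzyl bonds and two C8–Br bonds are traced back. Free phenols would not survive organometallic, oxidative and Lewis-acid steps, and both groups fall in one neutral hydrogenolysis. The demand is that HBr is buffered and that the benzylic C2–O1 bonds and interflavan bonds are not hydrogenolysed.

21 from 20 and 19: the C4(unit 2)–C8(unit 3) bond is cut. It is the only 4→8 bond, the type that forms with the natural regiochemistry of a flavan-4-yl cation, and the cut gives two halves with the same skeleton. The forward step must deliver 4β attack at C8 of the upper unit of 19, with the bromine at C8 of the lower unit blocking that site and excess 19 suppressing self-condensation of 20.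

20 from 19: the C4–O bond on the brominated unit is removed, so that the electrophilic half is the same dimer one oxidation level lower. The demand is site-selective benzylic C–H oxidation.

19 from 18: the O1–C2 bond of the upper unit is cut. C2 is benzylic to an electron-rich ring and can be closed by ionisation. The closure must place the C2 aryl cis to the C3 benzyloxy group.

18 from 15 and 16 (through 17): the C2–aryl bond to ring B is cut, so ring B arrives as a simple aryl nucleophile and what remains is a lactol, a masked aldehyde. C3 must not epimerise during the addition.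

15 from 10 and 11 (through 12, 13 and 14): C3–C4 and the hemiacetal bond O1–C2 are cut. This removes one ring and two stereocentres at once, and it turns the difficult 4→6 interflavan bond into an aryl–carbinol bond already present in 10. The forward step must set 3R and the 3,4-trans relation by catalyst control.

10 from 5 and 7 (through 8 and 9): the bond between the carbinol carbon and C6 of the epicatechin ring is cut. The 4→6 regiochemistry is thereby fixed by where the iodine sits. The demand is an iodine–magnesium exchange that leaves the bromine alone, and a phenol that does not quench the arylmagnesium.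

5 from 4, 3, 2 and 1: the carbon–iodine, carbon–bromine and five O–benzyl bonds are traced back to the chiral pool, which supplies C2 and C3 of the lower unit. The halogens must enter in the order of ring A nucleophilicity, C8 first and C6 second.

7 from 6: two O–benzyl bonds are cut; the hydrogen-bonded ortho hydroxyl must stay free.

## Other disconnections considered

Alternative 1: The cut is at the three C4–C4a bonds of units 1, 2 and 3. The product of the key step would be A1, the eicosabenzyl tetramer with bromine at C8 of unit 4, formed from the open-chain triol A2, in which three 1-aryl-2-benzyloxy-3-hydroxypropyl aryl ethers are linked through their carbinol carbons. Acid would ionise the three carbinols of A2, and each cation would be taken by the ortho carbon of its own 3,5-dioxygenated aryl ether, closing three pyran rings in one operation. In its favour, every interflavan bond is already in A2, so 4→6 versus 4→8 is fixed by connectivity and needs neither a bimolecular coupling nor an excess of one partner. On this point it is better than the chosen plan, and closing three rings at once is attractive. Against it, three C4 centres must form 4β by substrate control alone, from diaryl cations that can also be trapped by the wrong ring or by another molecule. A2 itself needs three separately built C2/C3 pairs and three aryl ether bonds at ionisable benzylic carbons. Only unit 4 would come from epicatechin, whereas the chosen plan takes two units from it and builds one dimer used twice, so the step count of this alternative should be much higher. Mechanistically both plans rely on stabilised benzylic cations, but the chosen plan sets C3 and C4 with a catalyst and not by a triple cyclisation under substrate control.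

Alternative 2: The cut is at O1–C2 and C3–C4 of unit 4. The product of the key step would be A3, the benzylated tetramer with a benzyldimethylsilyl group at C3 of unit 4. It would arise by warming the trimer-bound 2-(hydroxymethyl)phenol A4 with the (Z)-vinylsilane A5: water is lost from the hydroxymethylphenol part of A4 and the resulting heterodiene unit adds the alkene of A5 suprafacially. Tamao–Fleming oxidation (retention) and hydrogenolysis would then lead to 22. In its favour, the cis relation of the C2 aryl and C3 substituent follows from the alkene geometry in a concerted addition. That is better than the chosen plan, where the same relation in unit 1 depends on a conformational preference in step 9. Against it, the ring built is the bottom unit, which epicatechin supplies intact. The absolute sense of the addition would have to be induced by stereocentres far away in unit 3, so a mixture of (2R,3R) and (2S,3S) unit 4 is to be expected, whereas the chosen plan sets its new centres with a chiral catalyst. A4 is a trimer that still contains both a 4→6 and a 4→8 bond, so the real difficulty is untouched, and thermal or acidic unmasking on such a substrate endangers the interflavan bonds. In step economy it adds a ring construction and an oxidation to a trimer synthesis, so it is longer than the chosen plan.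

Alternative 3: The cut is at C4–C4a of unit 4. The product of the key step would be A6, the nonadecabenzyl tetramer with a free 3-hydroxyl on unit 4, formed from the O1-linked epoxypropyl ether A7. Sc(OTf)3 would activate the terminal epoxide and the ortho carbon of ring A would attack the CH2 terminus in a Friedel–Crafts alkylation. In its favour, no stereocentre is made in the key step. C2 and C3 would already be present in A7 as an enantiopure epoxy ether, which is at least equal to, and for C2 safer than, the chosen plan, and the free 3-hydroxyl of A6 is a handle the chosen route does not offer. Against it, unit 4 is again rebuilt instead of taken from epicatechin. Making A7 requires an aryl ether at a secondary benzylic carbon on a hindered phenolic oxygen of a trimer, with loss of configuration at C2 if that carbon ionises under the Lewis acid. The five-membered closure at the inner epoxide carbon competes, and the trimer with both interflavan bond types must still be made. The chosen plan deals with the 4→6 bond itself, which this alternative leaves open, and it is shorter.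

Key step: step 7

Assumption: the benzyl-protected halves (units 1–2 and units 3–4) are one and the same 8-bromo dimer, so 19 serves as both coupling partners, and the phenol of 7 is converted to its sodium phenoxide before the arylmagnesium is added, because a free phenol would protonate it.

## Route

Step 1
Reactants: 1 (−)-epicatechin
Product: 2 5,7,3',4'-tetra-O-benzylepicatechin
Conditions: BnBr (4.4 equiv), K2CO3, DMF, 0 °C → rt
Reagents that add atoms: benzyl bromide, BrCc1ccccc1
Why: Williamson etherification of the four phenols; K2CO3 does not deprotonate the secondary alcohol, so the 3-hydroxyl stays free and C2/C3 are untouched.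

Step 2
Reactants: 2 5,7,3',4'-tetra-O-benzylepicatechin
Product: 3 3,5,7,3',4'-penta-O-benzylepicatechin
Conditions: NaH, BnBr, n-Bu4NI (cat.), DMF, 0 °C → rt
Reagents that add atoms: benzyl bromide, BrCc1ccccc1
Why: Williamson etherification of the secondary alkoxide; with all phenols already capped there is no phenoxide that could open the pyran ring and epimerise C2.

Step 3
Reactants: 3 3,5,7,3',4'-penta-O-benzylepicatechin
Product: 4 8-bromo-penta-O-benzylepicatechin
Conditions: NBS (1.0 equiv), CH2Cl2, −78 °C → 0 °C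
Reagents that add atoms: N-bromosuccinimide, O=C1CCC(=O)N1Br
Why: Electrophilic aromatic bromination; C8 is the most nucleophilic ring A carbon of benzylated flavan-3-ols, and one equivalent at low temperature should stop at the monobromide. The bromine blocks C8 in every later step.

Step 4
Reactants: 4 8-bromo-penta-O-benzylepicatechin
Product: 5 8-bromo-6-iodo-penta-O-benzylepicatechin
Conditions: NIS (1.2 equiv), CF3CO2H (cat.), MeCN/CH2Cl2, 0 °C → rt, dark
Reagents that add atoms: N-iodosuccinimide, O=C1CCC(=O)N1I
Why: Electrophilic aromatic iodination at C6, the only free carbon left on the trioxygenated ring; ring B is far less activated. The iodide marks the future 4→6 attachment point.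

Step 5
Reactants: 6 2,4,6-trihydroxybenzaldehyde
Product: 7 4,6-bis(benzyloxy)-2-hydroxybenzaldehyde
Conditions: BnBr (2.05 equiv), K2CO3 (2.2 equiv), DMF, 0 °C → rt
Reagents that add atoms: benzyl bromide, BrCc1ccccc1
Why: Williamson etherification; the para hydroxyl and one ortho hydroxyl react, while the remaining ortho hydroxyl is held in the hydrogen bond to the formyl group and should resist alkylation.

Step 6
Reactants: 5 8-bromo-6-iodo-penta-O-benzylepicatechin; 7 4,6-bis(benzyloxy)-2-hydroxybenzaldehyde
Product: 10 [4,6-bis(benzyloxy)-2-hydroxyphenyl](8-bromo-penta-O-benzylepicatechin-6-yl)methanol (both carbinol epimers), via arylmagnesium chloride 8 (not isolated), via sodium phenoxide 9 (not isolated)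
Conditions: 5, i-PrMgCl·LiCl (1.05 equiv), THF, −20 °C; then 9 (from 7, NaH 1.0 equiv, THF, 0 °C; 1.3 equiv), −20 °C → rt; pH 7 phosphate buffer; Et3N-deactivated silica
Reagents that add atoms: none
Why: Iodine–magnesium exchange is much faster at the iodide than at the bromide and is helped by the two ortho ether oxygens; the arylmagnesium then adds 1,2 to the aldehyde (Grignard addition). Forming the phenoxide first prevents protonation of the arylmagnesium. The carbinol centre is formed without control and is erased in step 7; the neutral work-up avoids premature loss of water.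

Step 7
Reactants: 10 [4,6-bis(benzyloxy)-2-hydroxyphenyl](8-bromo-penta-O-benzylepicatechin-6-yl)methanol; 11 benzyloxyacetaldehyde
Product: 15 (3R)-3,5,7-tris(benzyloxy)-4-(8-bromo-penta-O-benzylepicatechin-6-yl)chroman-2-ol (3,4-trans; anomers), via o-quinone methide 12 (not isolated), via enamine 13 (not isolated), via hydroxy aldehyde 14 (not isolated)
Conditions: 11 (3 equiv, slow addition), (S)-α,α-diphenylprolinol trimethylsilyl ether (20 mol%), PhCO2H (20 mol%), CH2Cl2, rt
Reagents that add atoms: none
Why: The carboxylic acid should ionise the electron-rich benzhydrol 10 to the o-quinone methide 12 while the amine condenses with 11 to the E-enamine 13; attack of the enamine α-carbon on the exocyclic methide carbon forms C3–C4 and rearomatises ring A, and hydrolysis of the iminium ion releases hydroxy aldehyde 14 and the amine. This is the secondary-amine-catalysed Michael addition and hemiacetalisation of aldehydes with o-quinone methides generated in situ from o-hydroxybenzhydrols, a reaction type known to give 3,4-trans chroman-2-ols, applied here to an α-benzyloxy aldehyde and a more crowded methide. The pyran ring closes reversibly by 6-exo-trig addition of the phenol oxygen to the aldehyde (O1–C2), the lactol is the resting form, and its anomeric centre C2 forms as a mixture that is removed in step 8. C3 is set by the catalyst: the CPh2(OSiMe3) group covers one face of the s-trans E-enamine, so the electrophile is taken up on the open (Re) face, which corresponds to 3R. C4 is set by the relative topicity of the two trigonal carbons: the compact arrangement that keeps the enamine nitrogen near the methide oxygen (the topicity of syn-selective enamine additions to nitroalkenes) places the C3 benzyloxy and C4 aryl groups trans on the ring. The step needs catalyst control over the remote C2/C3 centres of the epicatechin fragment (five bonds from C4, so they should not bias the faces), alkylation at carbon and not at nitrogen (nitrogen adducts revert under the acid), and suppression of aldehyde self-aldolisation by slow addition of 11. The trans lactol is also the thermodynamically preferred C3 epimer, so any equilibration through the enamine should work in the same direction.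

Step 8
Reactants: 15 (3R)-3,5,7-tris(benzyloxy)-4-(8-bromo-penta-O-benzylepicatechin-6-yl)chroman-2-ol; 16 4-bromo-1,2-bis(benzyloxy)benzene
Product: 18 1-[3,4-bis(benzyloxy)phenyl]-2-(benzyloxy)-3-[4,6-bis(benzyloxy)-2-hydroxyphenyl]-3-(8-bromo-penta-O-benzylepicatechin-6-yl)propan-1-ol (C1 epimers), via aryl Grignard reagent 17 (not isolated)
Conditions: 16, Mg, THF (→ 17, 4 equiv); 15, THF, −20 °C → rt; aq NH4Cl
Reagents that add atoms: none
Why: Grignard addition to a lactol: the first equivalent deprotonates and opens 15 to the phenoxide aldehyde, the next adds to the carbonyl. The epimer mixture at the new carbinol is irrelevant because that centre is ionised in step 9; the hindered aryl bromide and the benzyl ethers are inert to the arylmagnesium.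

Step 9
Reactants: 18 1-[3,4-bis(benzyloxy)phenyl]-2-(benzyloxy)-3-[4,6-bis(benzyloxy)-2-hydroxyphenyl]-3-(8-bromo-penta-O-benzylepicatechin-6-yl)propan-1-ol
Product: 19 deca-O-benzyl epicatechin-(4β→6)-8-bromoepicatechin
Conditions: (1S)-(+)-10-camphorsulfonic acid (10 mol%), CH2Cl2, 0 °C → rt
Reagents that add atoms: none
Why: Acid-catalysed SN1 cyclodehydration: the 3,4-bis(benzyloxy)benzylic cation is captured by the phenol oxygen (O1–C2). The bulky C4 aryl should sit pseudoaxial to avoid the peri benzyloxy group at C5, which makes the trans C3 benzyloxy group axial (nearly cost-free in a chroman), so the closure with the C2 aryl equatorial is the 2,3-cis (2R) one.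

Step 10
Reactants: 19 deca-O-benzyl epicatechin-(4β→6)-8-bromoepicatechin
Product: 20 deca-O-benzyl epicatechin-(4β→6)-[8-bromo-4β-(2-ethoxyethoxy)epicatechin]
Conditions: DDQ (2 equiv), HOCH2CH2OEt (5 equiv), CH2Cl2, rt
Reagents that add atoms: 2-ethoxyethanol, CCOCCO
Why: DDQ benzylic oxidation (hydride abstraction, then trapping by the alcohol) at the C4 methylene of the lower unit, whose pseudoaxial hydrogen is aligned with the ring A π system. The methine hydrogen at C4 of the upper unit lies near the planes of both flanking rings and should be a poor hydride donor; the alkoxy group should enter trans to the C3 benzyloxy group, though its configuration is lost in step 11.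

Step 11
Reactants: 20 deca-O-benzyl epicatechin-(4β→6)-[8-bromo-4β-(2-ethoxyethoxy)epicatechin]; 19 deca-O-benzyl epicatechin-(4β→6)-8-bromoepicatechin
Product: 21 eicosa-O-benzyl epicatechin-(4β→6)-8-bromoepicatechin-(4β→8)-epicatechin-(4β→6)-8-bromoepicatechin
Conditions: 19 (3 equiv), Me3SiOTf (0.5 equiv), CH2Cl2, −78 → −40 °C; Et3N
Reagents that add atoms: none
Why: Lewis-acid ionisation of the C4 ether and Friedel–Crafts capture of the flavan-4-yl cation by C8 of the upper unit of 19; attack anti to the axial C3 benzyloxy group of the 2,3-cis unit sets the new 4β centre. C8 is the most nucleophilic free carbon, C8 of the lower unit is blocked by bromine, and the excess of 19 (recoverable) suppresses self-condensation of 20.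

Step 12
Reactants: 21 eicosa-O-benzyl epicatechin-(4β→6)-8-bromoepicatechin-(4β→8)-epicatechin-(4β→6)-8-bromoepicatechin
Product: 22 epicatechin-(4β→6)-epicatechin-(4β→8)-epicatechin-(4β→6)-epicatechin
Conditions: H2 (1 atm), Pd(OH)2/C, Et3N (3 equiv), THF/MeOH/H2O, rt; Sephadex LH-20
Reagents that add atoms: none
Why: Catalytic hydrogenolysis removes the twenty benzyl ethers and both aryl bromides in one operation; Et3N takes up the HBr that would otherwise threaten the acid-labile interflavan bonds. No stereocentre is touched.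

## Compound list

1 | (−)-epicatechin, (2R,3R) | Oc1cc(O)c2c(c1)O[C@H](c1ccc(O)c(O)c1)[C@H](O)C2 | starting material
2 | 5,7,3',4'-tetra-O-benzylepicatechin, (2R,3R) | c9ccccc9COc1cc(OCc9ccccc9)c2c(c1)O[C@H](c7ccc(OCc9ccccc9)c(OCc9ccccc9)c7)[C@H](O)C2 | intermediate
3 | 3,5,7,3',4'-penta-O-benzylepicatechin | c9ccccc9COc1cc(OCc9ccccc9)c2c(c1)O[C@H](c7ccc(OCc9ccccc9)c(OCc9ccccc9)c7)[C@H](OCc9ccccc9)C2 | intermediate
4 | 8-bromo-penta-O-benzylepicatechin | c9ccccc9COc1cc(OCc9ccccc9)c2c(c1Br)O[C@H](c7ccc(OCc9ccccc9)c(OCc9ccccc9)c7)[C@H](OCc9ccccc9)C2 | intermediate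
5 | 8-bromo-6-iodo-penta-O-benzylepicatechin | c9ccccc9COc1c(I)c(OCc9ccccc9)c2c(c1Br)O[C@H](c7ccc(OCc9ccccc9)c(OCc9ccccc9)c7)[C@H](OCc9ccccc9)C2 | intermediate
6 | 2,4,6-trihydroxybenzaldehyde | O=Cc1c(O)cc(O)cc1O | starting material
7 | 4,6-bis(benzyloxy)-2-hydroxybenzaldehyde | O=Cc1c(O)cc(OCc9ccccc9)cc1OCc9ccccc9 | intermediate
8 | (8-bromo-penta-O-benzylepicatechin-6-yl)magnesium chloride (LiCl complex) | c9ccccc9COc1c([Mg]Cl)c(OCc9ccccc9)c2c(c1Br)O[C@H](c7ccc(OCc9ccccc9)c(OCc9ccccc9)c7)[C@H](OCc9ccccc9)C2 | intermediate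
9 | sodium 3,5-bis(benzyloxy)-2-formylphenoxide | [Na+].[O-]c1cc(OCc9ccccc9)cc(OCc9ccccc9)c1C=O | intermediate
10 | [4,6-bis(benzyloxy)-2-hydroxyphenyl](8-bromo-penta-O-benzylepicatechin-6-yl)methanol, carbinol epimers | c9ccccc9COc1cc(OCc9ccccc9)c(c(O)c1)C(O)c1c(OCc9ccccc9)c(Br)c3c(c1OCc9ccccc9)C[C@@H](OCc9ccccc9)[C@@H](c7ccc(OCc9ccccc9)c(OCc9ccccc9)c7)O3 | intermediate
11 | benzyloxyacetaldehyde | O=CCOCc1ccccc1 | starting material
12 | 3,5-bis(benzyloxy)-6-[(8-bromo-penta-O-benzylepicatechin-6-yl)methylidene]cyclohexa-2,4-dien-1-one, double-bond geometry not fixed | O=C1C=C(OCc9ccccc9)C=C(OCc9ccccc9)C1=Cc1c(OCc9ccccc9)c(Br)c3c(c1OCc9ccccc9)C[C@@H](OCc9ccccc9)[C@@H](c7ccc(OCc9ccccc9)c(OCc9ccccc9)c7)O3 | intermediate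
13 | (S)-1-[(E)-2-(benzyloxy)ethenyl]-2-[diphenyl(trimethylsilyloxy)methyl]pyrrolidine | C[Si](C)(C)OC(c1ccccc1)(c1ccccc1)[C@@H]1CCCN1/C=C/OCc1ccccc1 | intermediate
14 | 2-(benzyloxy)-3-[4,6-bis(benzyloxy)-2-hydroxyphenyl]-3-(8-bromo-penta-O-benzylepicatechin-6-yl)propanal, open form of 15 with the same two stereocentres | O=C[C@H](OCc9ccccc9)[C@@H](c1c(OCc9ccccc9)c(Br)c3c(c1OCc9ccccc9)C[C@@H](OCc9ccccc9)[C@@H](c7ccc(OCc9ccccc9)c(OCc9ccccc9)c7)O3)c1c(O)cc(OCc9ccccc9)cc1OCc9ccccc9 | intermediate
15 | (3R)-3,5,7-tris(benzyloxy)-4-(8-bromo-penta-O-benzylepicatechin-6-yl)chroman-2-ol, 3,4-trans, anomers | c9ccccc9COc1cc(OCc9ccccc9)c2c(c1)OC(O)[C@H](OCc9ccccc9)[C@H]2c1c(OCc9ccccc9)c(Br)c3c(c1OCc9ccccc9)C[C@@H](OCc9ccccc9)[C@@H](c7ccc(OCc9ccccc9)c(OCc9ccccc9)c7)O3 | intermediate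
16 | 4-bromo-1,2-bis(benzyloxy)benzene | Brc1ccc(OCc2ccccc2)c(OCc2ccccc2)c1 | starting material
17 | 3,4-bis(benzyloxy)phenylmagnesium bromide | Br[Mg]c1ccc(OCc2ccccc2)c(OCc2ccccc2)c1 | intermediate
18 | 1-[3,4-bis(benzyloxy)phenyl]-2-(benzyloxy)-3-[4,6-bis(benzyloxy)-2-hydroxyphenyl]-3-(8-bromo-penta-O-benzylepicatechin-6-yl)propan-1-ol, C1 epimers, C2/C3 as in 15 | OC(c7ccc(OCc9ccccc9)c(OCc9ccccc9)c7)[C@H](OCc9ccccc9)[C@@H](c1c(OCc9ccccc9)c(Br)c3c(c1OCc9ccccc9)C[C@@H](OCc9ccccc9)[C@@H](c7ccc(OCc9ccccc9)c(OCc9ccccc9)c7)O3)c1c(O)cc(OCc9ccccc9)cc1OCc9ccccc9 | intermediate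
19 | deca-O-benzyl epicatechin-(4β→6)-8-bromoepicatechin (upper unit 2,3-cis-3,4-trans) | c9ccccc9COc1cc(OCc9ccccc9)c2c(c1)O[C@H](c7ccc(OCc9ccccc9)c(OCc9ccccc9)c7)[C@H](OCc9ccccc9)[C@H]2c1c(OCc9ccccc9)c(Br)c3c(c1OCc9ccccc9)C[C@@H](OCc9ccccc9)[C@@H](c7ccc(OCc9ccccc9)c(OCc9ccccc9)c7)O3 | intermediate
20 | deca-O-benzyl epicatechin-(4β→6)-[8-bromo-4β-(2-ethoxyethoxy)epicatechin] | c9ccccc9COc1cc(OCc9ccccc9)c2c(c1)O[C@H](c7ccc(OCc9ccccc9)c(OCc9ccccc9)c7)[C@H](OCc9ccccc9)[C@H]2c1c(OCc9ccccc9)c(Br)c3c(c1OCc9ccccc9)[C@H](OCCOCC)[C@@H](OCc9ccccc9)[C@@H](c7ccc(OCc9ccccc9)c(OCc9ccccc9)c7)O3 | intermediate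
21 | eicosa-O-benzyl epicatechin-(4β→6)-8-bromoepicatechin-(4β→8)-epicatechin-(4β→6)-8-bromoepicatechin | c9ccccc9COc1cc(OCc9ccccc9)c2c(c1)O[C@H](c7ccc(OCc9ccccc9)c(OCc9ccccc9)c7)[C@H](OCc9ccccc9)[C@H]2c1c(OCc9ccccc9)c(Br)c2c(c1OCc9ccccc9)[C@H](c1c(OCc9ccccc9)cc(OCc9ccccc9)c3c1O[C@H](c7ccc(OCc9ccccc9)c(OCc9ccccc9)c7)[C@H](OCc9ccccc9)[C@H]3c1c(OCc9ccccc9)c(Br)c3c(c1OCc9ccccc9)C[C@@H](OCc9ccccc9)[C@@H](c7ccc(OCc9ccccc9)c(OCc9ccccc9)c7)O3)[C@@H](OCc9ccccc9)[C@@H](c7ccc(OCc9ccccc9)c(OCc9ccccc9)c7)O2 | intermediate
22 | epicatechin-(4β→6)-epicatechin-(4β→8)-epicatechin-(4β→6)-epicatechin | Oc1cc(O)c2c(c1)O[C@H](c1ccc(O)c(O)c1)[C@H](O)[C@H]2c1c(O)cc2c(c1O)[C@H](c1c(O)cc(O)c3c1O[C@H](c1ccc(O)c(O)c1)[C@H](O)[C@H]3c1c(O)cc3c(c1O)C[C@@H](O)[C@@H](c1ccc(O)c(O)c1)O3)[C@@H](O)[C@@H](c1ccc(O)c(O)c1)O2 | target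

## Step count and least certain steps

Total: 12 steps. Longest linear sequence: 11 steps (steps 1–4 and 6–12 from 1); step 5 is a one-step side branch.

Step 7 (key step). Three things are most likely to go wrong, because the α-benzyloxy donor and the crowded methide stretch the scope of the reaction type. First, bond formation may be slow, because the methide carbon is screened by four ortho oxygen substituents; that would give time for self-aldolisation of 11 and for reversible alkylation of the amine. Second, facial discrimination at C4 may be weak: the two aryl groups on the trigonal carbon are of similar size, and the methide geometry cannot be taken as fixed, since the benzyloxy group next to the exocyclic carbon and the carbonyl oxygen compete for the position syn to the aryl group. Third, C3 may erode by enamine-mediated epimerisation. The fallback uses known chemistry and sets out from 3 and 4: DDQ oxidation of 3 in the presence of 2-ethoxyethanol should give 4β-(2-ethoxyethoxy)-penta-O-benzylepicatechin F1, and Me3SiOTf-promoted coupling of F1 with an excess of 4 should give attack at C6, the only free ring A carbon once C8 is brominated, anti to the C3 benzyloxy group. This returns to the route at 19 and replaces steps 4–9.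

Step 9. The closure may show poor selectivity between the two chair-like modes: the all-equatorial mode would give the C2 epimer. Loss of a proton from the cation to a benzyl enol ether would also endanger C3. The fallback replaces ionisation by a stereospecific displacement and sets out from 18. Oxidation of the benzylic carbinol with MnO2 (CH2Cl2) should convert both epimers into 1-[3,4-bis(benzyloxy)phenyl]-2-(benzyloxy)-3-[4,6-bis(benzyloxy)-2-hydroxyphenyl]-3-(8-bromo-penta-O-benzylepicatechin-6-yl)propan-1-one F2. Chelation-controlled reduction with Zn(BH4)2 (Et2O, −20 °C) should give the 1,2-anti carbinol F3. Mitsunobu closure (PPh3, DIAD, THF, 0 °C) with inversion at the carbinol carbon should then give the 2,3-cis pyran and return to the route at 19.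

Step 10. Hydride abstraction may occur at the wrong benzylic position (the C4 methine of the upper unit or a C2–H), may be slowed by the bromine and the twisted benzyloxy groups of the fully substituted ring, or may run on to the C4 ketone. The fallback confines the oxidation to a monomer, where it is established, and carries the C4 leaving group of unit 2 through the 4→6 coupling as a hindered aryl thioether, which a hard Lewis acid should leave alone and a soft activator should ionise. It sets out from 3. DDQ and 2-ethoxyethanol should give F1 as above, and NBS (1.0 equiv, CH2Cl2, −78 °C) should brominate C8 to give 8-bromo-4β-(2-ethoxyethoxy)-penta-O-benzylepicatechin F4. Exchange with 2,6-dimethylbenzenethiol (BF3·OEt2, CH2Cl2, −78 °C) should give 8-bromo-4β-(2,6-dimethylphenylthio)-penta-O-benzylepicatechin F5, the thiol entering trans to the C3 benzyloxy group. BF3·OEt2-promoted coupling of F1 (added slowly) with an excess of F5 should give attack at C6 of F5, its only free ring A carbon, and so deca-O-benzyl epicatechin-(4β→6)-[8-bromo-4β-(2,6-dimethylphenylthio)epicatechin] F6; the two ortho methyl groups should keep the sulfur from capturing the cation. Activation of the sulfide of F6 with I2 and Ag2O (CH2Cl2, −78 → −20 °C) in the presence of an excess of 19 should form the 4→8 bond and return to the route at 21.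

Step 11. The cation from 20 may self-condense through the free C6 and C8 of its own upper unit, may attack C6 instead of C8 of 19, or the Lewis acid may cleave interflavan bonds. The fallback caps the upper unit and sets out from 19. NBS (2.2 equiv, CH2Cl2) should give the 6,8-dibromo upper unit, tribromide F7. DDQ and 2-ethoxyethanol should give its C4 ether F8. Me3SiOTf coupling of F8 with a near-equimolar amount of 19 should give the tetrabromo eicosa-O-benzyl tetramer F9. Hydrogenolysis over Pd(OH)2/C with additional Et3N removes all four bromines with the benzyl groups and returns to the route at 22.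

## Further compounds

F1 | step 7 | 4β-(2-ethoxyethoxy)-3,5,7,3',4'-penta-O-benzylepicatechin | c9ccccc9COc1cc(OCc9ccccc9)c2c(c1)O[C@H](c7ccc(OCc9ccccc9)c(OCc9ccccc9)c7)[C@H](OCc9ccccc9)[C@H]2OCCOCC
F2 | step 9 | 1-[3,4-bis(benzyloxy)phenyl]-2-(benzyloxy)-3-[4,6-bis(benzyloxy)-2-hydroxyphenyl]-3-(8-bromo-penta-O-benzylepicatechin-6-yl)propan-1-one | O=C(c7ccc(OCc9ccccc9)c(OCc9ccccc9)c7)[C@H](OCc9ccccc9)[C@@H](c1c(OCc9ccccc9)c(Br)c3c(c1OCc9ccccc9)C[C@@H](OCc9ccccc9)[C@@H](c7ccc(OCc9ccccc9)c(OCc9ccccc9)c7)O3)c1c(O)cc(OCc9ccccc9)cc1OCc9ccccc9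
F3 | step 9 | single carbinol epimer of 18 with the hydroxyl 1,2-anti to the neighbouring benzyloxy group | O[C@@H](c7ccc(OCc9ccccc9)c(OCc9ccccc9)c7)[C@H](OCc9ccccc9)[C@@H](c1c(OCc9ccccc9)c(Br)c3c(c1OCc9ccccc9)C[C@@H](OCc9ccccc9)[C@@H](c7ccc(OCc9ccccc9)c(OCc9ccccc9)c7)O3)c1c(O)cc(OCc9ccccc9)cc1OCc9ccccc9
F4 | step 10 | 8-bromo-4β-(2-ethoxyethoxy)-penta-O-benzylepicatechin | c9ccccc9COc1cc(OCc9ccccc9)c2c(c1Br)O[C@H](c7ccc(OCc9ccccc9)c(OCc9ccccc9)c7)[C@H](OCc9ccccc9)[C@H]2OCCOCC
F5 | step 10 | 8-bromo-4β-(2,6-dimethylphenylthio)-penta-O-benzylepicatechin | c9ccccc9COc1cc(OCc9ccccc9)c2c(c1Br)O[C@H](c7ccc(OCc9ccccc9)c(OCc9ccccc9)c7)[C@H](OCc9ccccc9)[C@H]2Sc8c(C)cccc8C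
F6 | step 10 | deca-O-benzyl epicatechin-(4β→6)-[8-bromo-4β-(2,6-dimethylphenylthio)epicatechin] | c9ccccc9COc1cc(OCc9ccccc9)c2c(c1)O[C@H](c7ccc(OCc9ccccc9)c(OCc9ccccc9)c7)[C@H](OCc9ccccc9)[C@H]2c1c(OCc9ccccc9)c(Br)c3c(c1OCc9ccccc9)[C@H](Sc8c(C)cccc8C)[C@@H](OCc9ccccc9)[C@@H](c7ccc(OCc9ccccc9)c(OCc9ccccc9)c7)O3
F7 | step 11 | deca-O-benzyl 6,8-dibromoepicatechin-(4β→6)-8-bromoepicatechin | c9ccccc9COc1c(Br)c(OCc9ccccc9)c2c(c1Br)O[C@H](c7ccc(OCc9ccccc9)c(OCc9ccccc9)c7)[C@H](OCc9ccccc9)[C@H]2c1c(OCc9ccccc9)c(Br)c3c(c1OCc9ccccc9)C[C@@H](OCc9ccccc9)[C@@H](c7ccc(OCc9ccccc9)c(OCc9ccccc9)c7)O3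
F8 | step 11 | deca-O-benzyl 6,8-dibromoepicatechin-(4β→6)-[8-bromo-4β-(2-ethoxyethoxy)epicatechin] | c9ccccc9COc1c(Br)c(OCc9ccccc9)c2c(c1Br)O[C@H](c7ccc(OCc9ccccc9)c(OCc9ccccc9)c7)[C@H](OCc9ccccc9)[C@H]2c1c(OCc9ccccc9)c(Br)c3c(c1OCc9ccccc9)[C@H](OCCOCC)[C@@H](OCc9ccccc9)[C@@H](c7ccc(OCc9ccccc9)c(OCc9ccccc9)c7)O3
F9 | step 11 | eicosa-O-benzyl 6,8-dibromoepicatechin-(4β→6)-8-bromoepicatechin-(4β→8)-epicatechin-(4β→6)-8-bromoepicatechin | c9ccccc9COc1c(Br)c(OCc9ccccc9)c2c(c1Br)O[C@H](c7ccc(OCc9ccccc9)c(OCc9ccccc9)c7)[C@H](OCc9ccccc9)[C@H]2c1c(OCc9ccccc9)c(Br)c2c(c1OCc9ccccc9)[C@H](c1c(OCc9ccccc9)cc(OCc9ccccc9)c3c1O[C@H](c7ccc(OCc9ccccc9)c(OCc9ccccc9)c7)[C@H](OCc9ccccc9)[C@H]3c1c(OCc9ccccc9)c(Br)c3c(c1OCc9ccccc9)C[C@@H](OCc9ccccc9)[C@@H](c7ccc(OCc9ccccc9)c(OCc9ccccc9)c7)O3)[C@@H](OCc9ccccc9)[C@@H](c7ccc(OCc9ccccc9)c(OCc9ccccc9)c7)O2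
A1 | alternative 1 | eicosa-O-benzyl epicatechin-(4β→6)-epicatechin-(4β→8)-epicatechin-(4β→6)-8-bromoepicatechin | c9ccccc9COc1cc(OCc9ccccc9)c2c(c1)O[C@H](c7ccc(OCc9ccccc9)c(OCc9ccccc9)c7)[C@H](OCc9ccccc9)[C@H]2c1c(OCc9ccccc9)cc2c(c1OCc9ccccc9)[C@H](c1c(OCc9ccccc9)cc(OCc9ccccc9)c3c1O[C@H](c7ccc(OCc9ccccc9)c(OCc9ccccc9)c7)[C@H](OCc9ccccc9)[C@H]3c1c(OCc9ccccc9)c(Br)c3c(c1OCc9ccccc9)C[C@@H](OCc9ccccc9)[C@@H](c7ccc(OCc9ccccc9)c(OCc9ccccc9)c7)O3)[C@@H](OCc9ccccc9)[C@@H](c7ccc(OCc9ccccc9)c(OCc9ccccc9)c7)O2
A2 | alternative 1 | open-chain tris(aryl ether) triol, three carbinol centres unspecified, bottom unit 8-bromo-penta-O-benzylepicatechin-6-yl | c9ccccc9COc1cc(OCc9ccccc9)cc(O[C@H](c7ccc(OCc9ccccc9)c(OCc9ccccc9)c7)[C@H](OCc9ccccc9)C(O)c2c(OCc9ccccc9)cc(O[C@H](c7ccc(OCc9ccccc9)c(OCc9ccccc9)c7)[C@H](OCc9ccccc9)C(O)c3c(OCc9ccccc9)cc(OCc9ccccc9)cc3O[C@H](c7ccc(OCc9ccccc9)c(OCc9ccccc9)c7)[C@H](OCc9ccccc9)C(O)c3c(OCc9ccccc9)c(Br)c4c(c3OCc9ccccc9)C[C@@H](OCc9ccccc9)[C@@H](c7ccc(OCc9ccccc9)c(OCc9ccccc9)c7)O4)cc2OCc9ccccc9)c1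
A3 | alternative 2 | nonadeca-O-benzyl tetramer carrying a benzyldimethylsilyl group at C3 of the bottom unit | c9ccccc9COc1cc(OCc9ccccc9)c2c(c1)O[C@H](c7ccc(OCc9ccccc9)c(OCc9ccccc9)c7)[C@H](OCc9ccccc9)[C@H]2c1c(OCc9ccccc9)cc2c(c1OCc9ccccc9)[C@H](c1c(OCc9ccccc9)cc(OCc9ccccc9)c3c1O[C@H](c7ccc(OCc9ccccc9)c(OCc9ccccc9)c7)[C@H](OCc9ccccc9)[C@H]3c1c(OCc9ccccc9)cc3c(c1OCc9ccccc9)C[C@@H]([Si](C)(C)Cc9ccccc9)[C@@H](c7ccc(OCc9ccccc9)c(OCc9ccccc9)c7)O3)[C@@H](OCc9ccccc9)[C@@H](c7ccc(OCc9ccccc9)c(OCc9ccccc9)c7)O2
A4 | alternative 2 | benzylated trimer (units 1–3) carrying at C4 of its lowest unit a 2,6-bis(benzyloxy)-4-hydroxy-3-(hydroxymethyl)phenyl ring | c9ccccc9COc1cc(OCc9ccccc9)c2c(c1)O[C@H](c7ccc(OCc9ccccc9)c(OCc9ccccc9)c7)[C@H](OCc9ccccc9)[C@H]2c1c(OCc9ccccc9)cc2c(c1OCc9ccccc9)[C@H](c1c(OCc9ccccc9)cc(OCc9ccccc9)c3c1O[C@H](c7ccc(OCc9ccccc9)c(OCc9ccccc9)c7)[C@H](OCc9ccccc9)[C@H]3c1c(OCc9ccccc9)cc(O)c(CO)c1OCc9ccccc9)[C@@H](OCc9ccccc9)[C@@H](c7ccc(OCc9ccccc9)c(OCc9ccccc9)c7)O2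
A5 | alternative 2 | (Z)-benzyl{2-[3,4-bis(benzyloxy)phenyl]ethenyl}dimethylsilane | C[Si](C)(Cc1ccccc1)/C=C\c1ccc(OCc2ccccc2)c(OCc2ccccc2)c1
A6 | alternative 3 | nonadeca-O-benzyl tetramer with a free 3-hydroxyl on the bottom unit | c9ccccc9COc1cc(OCc9ccccc9)c2c(c1)O[C@H](c7ccc(OCc9ccccc9)c(OCc9ccccc9)c7)[C@H](OCc9ccccc9)[C@H]2c1c(OCc9ccccc9)cc2c(c1OCc9ccccc9)[C@H](c1c(OCc9ccccc9)cc(OCc9ccccc9)c3c1O[C@H](c7ccc(OCc9ccccc9)c(OCc9ccccc9)c7)[C@H](OCc9ccccc9)[C@H]3c1c(OCc9ccccc9)cc3c(c1OCc9ccccc9)C[C@@H](O)[C@@H](c7ccc(OCc9ccccc9)c(OCc9ccccc9)c7)O3)[C@@H](OCc9ccccc9)[C@@H](c7ccc(OCc9ccccc9)c(OCc9ccccc9)c7)O2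
A7 | alternative 3 | benzylated trimer (units 1–3) carrying at C4 of its lowest unit a 2,6-bis(benzyloxy)-4-[1-aryl-2,3-epoxypropoxy]phenyl ring, configured as C2 and C3 of the bottom unit | c9ccccc9COc1cc(OCc9ccccc9)c2c(c1)O[C@H](c7ccc(OCc9ccccc9)c(OCc9ccccc9)c7)[C@H](OCc9ccccc9)[C@H]2c1c(OCc9ccccc9)cc2c(c1OCc9ccccc9)[C@H](c1c(OCc9ccccc9)cc(OCc9ccccc9)c3c1O[C@H](c7ccc(OCc9ccccc9)c(OCc9ccccc9)c7)[C@H](OCc9ccccc9)[C@H]3c1c(OCc9ccccc9)cc(O[C@H](c7ccc(OCc9ccccc9)c(OCc9ccccc9)c7)[C@H]4CO4)cc1OCc9ccccc9)[C@@H](OCc9ccccc9)[C@@H](c7ccc(OCc9ccccc9)c(OCc9ccccc9)c7)O2
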